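**Remark on the chemistry:** the target has no stereogenic element (two planar arenes joined by an ester), so no enantiomer has to be chosen. The stereocentres of the transient aldol adducts 8 and 12 are erased on aromatization. N‑Methoxy‑N‑methylhexanamide (5) is taken as a catalogue compound.

Atom labels: ring A = C1–C6 of the 2,4‑dimethoxy‑6‑pentylbenzoyl unit, with C7 its ester carbonyl. Ring B = C1'–C6' of the 2‑hydroxy‑6‑pentylbenzoic acid unit, with O4' its ester oxygen.

## Retrosynthetic overview

1. 16 ⇐ 15 by opening the salicylate acetonide that masks C1'–CO2H and C2'–OH of ring B; 15 ⇐ 13 by methylation of O2 and O4 of ring A.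
2. Key cut in 13: the depside bond C7(=O)–O4' and the ring A bond C1–C6 are broken together, so ring A becomes an acyclic 3,5,7‑triketo acyl chain, i.e. acylketene 10 (from diketo‑dioxinone 7) plus phenol 9.
3. Ring B of 9 comes from the same 7 by amine‑induced aldol cycloaromatization (bond C1'–C6'). The feature used: rings A and B are the same 6‑pentyl‑β‑resorcylate tetraketide, and the C7 ester sits exactly at the acyl terminus of that polyketide.
4. 7 ⇐ dioxinone 1 + acetyl chloride 2 + Weinreb amide 5 by two enolate acylations.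
5. Ring order: ring B first (step 3), ring A last (step 4), built de novo on the phenol oxygen of ring B.

Key step: step 4

## Route

Step 1
Reactants: 1 2,2,6‑trimethyl‑4H‑1,3‑dioxin‑4‑one; 2 acetyl chloride
Product: 4 2,2‑dimethyl‑6‑(2‑oxopropyl)‑4H‑1,3‑dioxin‑4‑one, via lithium dienolate 3 (not isolated)
Conditions: LiHMDS (2 equiv), THF, −78 °C; then 2, −78 °C; aq. NH4Cl
Reagents that add atoms: none
Why: LiHMDS removes a proton from the C6‑methyl of the vinylogous ester to give dienolate 3, which acetyl chloride acylates at the γ‑carbon (γ‑selective crossed Claisen acylation of a dioxinone dienolate), while the second equivalent of base stores the more acidic product as its enolate and so prevents double acylation.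

Step 2
Reactants: 4 2,2‑dimethyl‑6‑(2‑oxopropyl)‑4H‑1,3‑dioxin‑4‑one; 5 N‑methoxy‑N‑methylhexanamide
Product: 7 6‑(2,4‑dioxononyl)‑2,2‑dimethyl‑4H‑1,3‑dioxin‑4‑one, via dilithium dianion 6 (not isolated)
Conditions: LDA (2.2 equiv), THF, −78 °C; then 5, −78 → −20 °C; aq. NH4Cl
Reagents that add atoms: none
Why: LDA removes first the doubly activated ring‑side CH2 proton and then a terminal CH3 proton, and the more basic terminal carbanion of 6 adds to the Weinreb amide to form a chelated tetrahedral adduct that releases the 1,3‑diketone only on quench (Claisen‑type acylation of a dicarbonyl dianion, Weinreb ketone synthesis), so over‑addition should not occur.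

Step 3
Reactants: 7 6‑(2,4‑dioxononyl)‑2,2‑dimethyl‑4H‑1,3‑dioxin‑4‑one
Product: 9 7‑hydroxy‑2,2‑dimethyl‑5‑pentyl‑4H‑1,3‑benzodioxin‑4‑one, via bicyclic aldol adduct 8 (not isolated)
Conditions: Et3N, CH2Cl2, rt
Reagents that add atoms: none
Why: Amine‑mediated intramolecular aldol addition of dioxinone C5 to the hexanoyl ketone gives 8, which loses water and enolizes to aromatic ring B (biomimetic cycloaromatization of a diketo‑dioxinone to an acetonide‑masked β‑resorcylate); the dioxinone is kept because neither heat nor a nucleophile is present, and the product has only O4' free while C1'–CO2H and C2'–OH are already locked in the acetonide.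

Step 4
Reactants: 7 6‑(2,4‑dioxononyl)‑2,2‑dimethyl‑4H‑1,3‑dioxin‑4‑one (second portion); 9 7‑hydroxy‑2,2‑dimethyl‑5‑pentyl‑4H‑1,3‑benzodioxin‑4‑one
Product: 13 2,2‑dimethyl‑4‑oxo‑5‑pentyl‑4H‑1,3‑benzodioxin‑7‑yl 2,4‑dihydroxy‑6‑pentylbenzoate, via acylketene 10 (not isolated), via aryl trioxododecanoate 11 (not isolated), via cyclic aldol adduct 12 (not isolated)
Conditions: slow addition of 7 to 9 (1.5 equiv), PhMe, 110 °C; then Et3N, CH2Cl2, rt; then TFA, rt
Reagents that add atoms: none
Why: Heating 7 causes retro‑hetero‑Diels–Alder loss of acetone to acylketene 10, which the only free hydroxyl of 9 (O4') attacks to form the depside bond C7–O4' in 11; Et3N then induces aldol addition of the methylene between ester and ketone to the hexanoyl carbonyl to give 12 (ring A bond C1–C6), and TFA dehydrates 12 to the arene. The closest known reaction type is the dioxinone thermolysis, alcohol trapping and aldol aromatization sequence of biomimetic resorcylate synthesis, together with the acetoacetylation of phenols by dioxinone‑derived acylketenes. Ring A closes in a 6‑(enolendo)‑exo‑trig aldol mode, followed by dehydration and enolization. Product 13 has no stereocentre, and the two stereocentres of 12 form as a mixture and are erased on aromatization. The step needs capture of 10 by the phenol in preference to O‑cyclization of 10 to a 4‑hydroxy‑2‑pyrone, which slow addition of 7 to an excess of hot 9, the only protic nucleophile present, should secure. It also needs the aldol course in preference to Claisen closure, lactonization or reversion to the ketene with loss of the aryloxide, which a mild amine base at room temperature in an alkoxide‑free medium should favour.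

Step 5
Reactants: 13 2,2‑dimethyl‑4‑oxo‑5‑pentyl‑4H‑1,3‑benzodioxin‑7‑yl 2,4‑dihydroxy‑6‑pentylbenzoate
Product: 15 2,2‑dimethyl‑4‑oxo‑5‑pentyl‑4H‑1,3‑benzodioxin‑7‑yl 2,4‑dimethoxy‑6‑pentylbenzoate, via monomethyl ether 14 (not isolated)
Conditions: MeI (excess), K2CO3, dry DMF, rt → 40 °C
Reagents that add atoms: iodomethane, CI
Why: Williamson ether synthesis in which the free O4–H reacts first and the hydrogen‑bonded O2–H follows in the dipolar aprotic solvent; only ring A is methylated because ring B has no free hydroxyl or carboxyl, and the absence of any nucleophile other than the phenoxides should keep the acetonide and the aryl ester intact.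

Step 6
Reactants: 15 2,2‑dimethyl‑4‑oxo‑5‑pentyl‑4H‑1,3‑benzodioxin‑7‑yl 2,4‑dimethoxy‑6‑pentylbenzoate
Product: 16 4‑[(2,4‑dimethoxy‑6‑pentylbenzoyl)oxy]‑2‑hydroxy‑6‑pentylbenzoic acid (CNP0139062.0)
Conditions: LiOH (3 equiv), THF/H2O, 0 °C → rt; then 1 M HCl to pH 3, 0 °C
Reagents that add atoms: lithium hydroxide, [Li+].[OH-]
Why: Acyl‑oxygen (BAc2) opening of the activated, planar benzodioxinone carbonyl by hydroxide, after which the hemiketal alkoxide collapses irreversibly to acetone and the C2' phenoxide; the depside carbonyl C7 should survive because it is flanked by OMe and pentyl (di‑ortho‑substituted, twisted out of the ring plane), has no ortho or para phenoxide for an elimination pathway, and is attached after ring opening to an electron‑rich dianionic ring B; cold acidification avoids decarboxylation of the β‑resorcylic acid.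

## Compound list

1 | 2,2,6‑trimethyl‑4H‑1,3‑dioxin‑4‑one | CC1=CC(=O)OC(C)(C)O1 | starting material
2 | acetyl chloride | CC(Cl)=O | starting material
3 | lithium 2,2‑dimethyl‑6‑methylidene‑6H‑1,3‑dioxin‑4‑olate (lithium dienolate of 1) | [Li+].C=C1C=C([O-])OC(C)(C)O1 | intermediate (not isolated)
4 | 2,2‑dimethyl‑6‑(2‑oxopropyl)‑4H‑1,3‑dioxin‑4‑one | CC(=O)CC1=CC(=O)OC(C)(C)O1 | intermediate
5 | N‑methoxy‑N‑methylhexanamide | CCCCCC(=O)N(C)OC | starting material
6 | dilithium dianion of 4 (bis‑enolate) | [Li+].[Li+].C=C([O-])C=C1C=C([O-])OC(C)(C)O1 | intermediate (not isolated)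
7 | 6‑(2,4‑dioxononyl)‑2,2‑dimethyl‑4H‑1,3‑dioxin‑4‑one | CCCCCC(=O)CC(=O)CC1=CC(=O)OC(C)(C)O1 | intermediate
8 | 5‑hydroxy‑2,2‑dimethyl‑5‑pentyl‑5,6‑dihydro‑4H‑1,3‑benzodioxine‑4,7(4aH)‑dione (mixture of stereoisomers) | CCCCCC1(O)CC(=O)C=C2OC(C)(C)OC(=O)C12 | intermediate (not isolated)
9 | 7‑hydroxy‑2,2‑dimethyl‑5‑pentyl‑4H‑1,3‑benzodioxin‑4‑one | CCCCCc1cc(O)cc2OC(C)(C)OC(=O)c12 | intermediate
10 | dodec‑1‑ene‑1,3,5,7‑tetrone (acylketene) | CCCCCC(=O)CC(=O)CC(=O)C=C=O | intermediate (not isolated)
11 | 2,2‑dimethyl‑4‑oxo‑5‑pentyl‑4H‑1,3‑benzodioxin‑7‑yl 3,5,7‑trioxododecanoate | CCCCCC(=O)CC(=O)CC(=O)CC(=O)Oc1cc(CCCCC)c2C(=O)OC(C)(C)Oc2c1 | intermediate (not isolated)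
12 | 2,2‑dimethyl‑4‑oxo‑5‑pentyl‑4H‑1,3‑benzodioxin‑7‑yl 2‑hydroxy‑4,6‑dioxo‑2‑pentylcyclohexane‑1‑carboxylate (mixture of stereoisomers) | CCCCCC1(O)CC(=O)CC(=O)C1C(=O)Oc1cc(CCCCC)c2C(=O)OC(C)(C)Oc2c1 | intermediate (not isolated)
13 | 2,2‑dimethyl‑4‑oxo‑5‑pentyl‑4H‑1,3‑benzodioxin‑7‑yl 2,4‑dihydroxy‑6‑pentylbenzoate | CCCCCc1cc(O)cc(O)c1C(=O)Oc1cc(CCCCC)c2C(=O)OC(C)(C)Oc2c1 | intermediate
14 | 2,2‑dimethyl‑4‑oxo‑5‑pentyl‑4H‑1,3‑benzodioxin‑7‑yl 2‑hydroxy‑4‑methoxy‑6‑pentylbenzoate | CCCCCc1cc(OC)cc(O)c1C(=O)Oc1cc(CCCCC)c2C(=O)OC(C)(C)Oc2c1 | intermediate (not isolated)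
15 | 2,2‑dimethyl‑4‑oxo‑5‑pentyl‑4H‑1,3‑benzodioxin‑7‑yl 2,4‑dimethoxy‑6‑pentylbenzoate | CCCCCc1cc(OC)cc(OC)c1C(=O)Oc1cc(CCCCC)c2C(=O)OC(C)(C)Oc2c1 | intermediate
16 | 4‑[(2,4‑dimethoxy‑6‑pentylbenzoyl)oxy]‑2‑hydroxy‑6‑pentylbenzoic acid | CCCCCc1cc(OC(=O)c2c(CCCCC)cc(OC)cc2OC)cc(O)c1C(=O)O | target

## Step count and risks

Total step count: 6. Longest linear sequence: 6 (1 → 4 → 7 → 9 → 13 → 15 → 16; compound 7 feeds both step 3 and step 4).

**Steps most likely to fail**

**Step 4 (key step).** The acylketene may cyclize through its own enol oxygen to a 4‑hydroxy‑2‑pyrone faster than the electron‑poor phenol captures it. The aryl triketo ester may also lose its aryloxide (lactonization, Claisen closure or reversion to the ketene) before the aldol closure.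

Fallback: ring A is brought in preformed and the ester is made by mixed‑anhydride acylation. The fallback sets out from 9 and returns to the route at 15, so step 5 is no longer needed. Purchased 1,3‑dimethoxy‑5‑pentylbenzene F1 is brominated para to one methoxy group and ortho to the pentyl chain (NBS, MeCN, 0 °C) to give 1‑bromo‑2,4‑dimethoxy‑6‑pentylbenzene F2. Bromine–lithium exchange (n‑BuLi, THF, −78 °C) gives (2,4‑dimethoxy‑6‑pentylphenyl)lithium F3, which is carboxylated with CO2 and acidified to 2,4‑dimethoxy‑6‑pentylbenzoic acid F4. Trifluoroacetic anhydride in toluene at rt converts F4 into 2,4‑dimethoxy‑6‑pentylbenzoic trifluoroacetic anhydride F5 in the flask, which acylates the single free hydroxyl of 9 to give 15.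

**Step 6.** Acyl cleavage may occur at the wrong carbonyl (hydroxide attack on the depside ester C7 in competition with the benzodioxinone), and the product acid may decarboxylate on acidification.

Fallback: the acid is released by hydrogenolysis instead of acyl cleavage. The fallback sets out from 9 and returns at 16. The acetonide of 9 is opened with benzyl alcohol and Cs2CO3 (60 °C) to benzyl 2,4‑dihydroxy‑6‑pentylbenzoate F6. The non‑chelated O4'–H of F6 is acylated selectively by the mixed anhydride F5, made as above from acid F4 with trifluoroacetic anhydride in toluene, to give benzyl 4‑[(2,4‑dimethoxy‑6‑pentylbenzoyl)oxy]‑2‑hydroxy‑6‑pentylbenzoate F7. Hydrogenolysis (H2, Pd/C, EtOAc, rt) then frees the acid 16 under neutral conditions.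

**Step 2.** Proton transfer from the product or from the α‑CH2 of the amide may quench the dianion, so that conversion stalls or the enolate is O‑acylated.

Fallback: the C–C bond is made by aldol addition and the oxidation level is adjusted afterwards. The fallback sets out from 4 and returns at 7. Dianion 6 (LDA, THF, −78 °C) is added to purchased hexanal F8 to give racemic 6‑(4‑hydroxy‑2‑oxononyl)‑2,2‑dimethyl‑4H‑1,3‑dioxin‑4‑one F9. Dess–Martin periodinane (CH2Cl2, 0 °C) oxidizes the β‑hydroxy ketone of F9 to the 1,3‑diketone 7.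

## Further compounds

F1 | step 4 | 1,3‑dimethoxy‑5‑pentylbenzene (purchased) | CCCCCc1cc(OC)cc(OC)c1
F2 | step 4 | 1‑bromo‑2,4‑dimethoxy‑6‑pentylbenzene | CCCCCc1cc(OC)cc(OC)c1Br
F3 | step 4 | (2,4‑dimethoxy‑6‑pentylphenyl)lithium (not isolated) | [Li]c1c(CCCCC)cc(OC)cc1OC
F4 | step 4 | 2,4‑dimethoxy‑6‑pentylbenzoic acid | CCCCCc1cc(OC)cc(OC)c1C(=O)O
F5 | step 4 | 2,4‑dimethoxy‑6‑pentylbenzoic trifluoroacetic anhydride (not isolated) | CCCCCc1cc(OC)cc(OC)c1C(=O)OC(=O)C(F)(F)F
F6 | step 6 | benzyl 2,4‑dihydroxy‑6‑pentylbenzoate | CCCCCc1cc(O)cc(O)c1C(=O)OCc1ccccc1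
F7 | step 6 | benzyl 4‑[(2,4‑dimethoxy‑6‑pentylbenzoyl)oxy]‑2‑hydroxy‑6‑pentylbenzoate | CCCCCc1cc(OC(=O)c2c(CCCCC)cc(OC)cc2OC)cc(O)c1C(=O)OCc1ccccc1
F8 | step 2 | hexanal (purchased) | CCCCCC=O
F9 | step 2 | 6‑(4‑hydroxy‑2‑oxononyl)‑2,2‑dimethyl‑4H‑1,3‑dioxin‑4‑one (racemic) | CCCCCC(O)CC(=O)CC1=CC(=O)OC(C)(C)O1
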